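**Retrosynthetic overview**
1. Target 15 ⇐ bis-MOM lactone 14 by acid deprotection (last step).
2. The lactone (the only ring formed, in the penultimate step) ⇐ Pd-catalysed cyclocarbonylation of (R)-homopropargylic alcohol 13 with CO. This closes the ring, brings in C=O and fixes the E-benzylidene by syn addition, so no aldol condensation is used.
3. 13 ⇐ (S)-1,4-enyne 11 by ozonolysis/NaBH4 (the vinyl group is a masked CH2OH).
4. 11 ⇐ E-allylic phosphate 6 + aryl alkynylalane 10 by Cu-catalysed enantioselective SN2′ alkynylation, which sets the single stereocentre while joining the two halves.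
5. 6 ⇐ eugenol (MOM, cross-metathesis, DIBAL-H, phosphorylation); 10 ⇐ 3-hydroxy-4,5-dimethoxybenzaldehyde (MOM, Ohira–Bestmann, DIBAL-H).

Assumption: the catalysts (Hoveyda–Grubbs II, the chiral sulfonate-NHC–Ag precatalyst) are treated as purchasable or separately prepared reagents, and the NHC enantiomer used is the one that gives (S)-11 (to be confirmed by Mosher analysis of 13).

**Step 1**
Reactants: 1 eugenol (4-allyl-2-methoxyphenol)
Product: 2 4-allyl-2-methoxy-1-(methoxymethoxy)benzene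
Conditions: MOMCl (1.3 equiv), i-Pr2NEt (1.5 equiv), CH2Cl2, 0 °C → rt
Reagents that add atoms: chloromethyl methyl ether (MOMCl), COCCl
Why: Base-mediated O-alkylation of the phenol (MOM protection) so that it survives DIBAL-H, the alane and the Pd step; no stereocentre.

**Step 2**
Reactants: 2 4-allyl-2-methoxy-1-(methoxymethoxy)benzene; 3 methyl acrylate (3 equiv)
Product: 4 methyl (2E)-4-[3-methoxy-4-(methoxymethoxy)phenyl]but-2-enoate
Conditions: Hoveyda–Grubbs II (2 mol %), 1,4-benzoquinone (10 mol %), CH2Cl2, 40 °C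
Reagents that add atoms: none
Why: Ru-catalysed olefin cross-metathesis of an allylarene with excess acrylate is strongly E-selective and loses only ethene; benzoquinone suppresses allyl-to-propenyl isomerisation.

**Step 3**
Reactants: 4 methyl (2E)-4-[3-methoxy-4-(methoxymethoxy)phenyl]but-2-enoate
Product: 5 (2E)-4-[3-methoxy-4-(methoxymethoxy)phenyl]but-2-en-1-ol
Conditions: DIBAL-H (2.2 equiv), CH2Cl2, −78 °C; Rochelle salt work-up
Reagents that add atoms: none
Why: DIBAL-H 1,2-reduction of the enoate gives the E-allylic alcohol without touching the alkene or the MOM acetal.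

**Step 4**
Reactants: 5 (2E)-4-[3-methoxy-4-(methoxymethoxy)phenyl]but-2-en-1-ol
Product: 6 diethyl (2E)-4-[3-methoxy-4-(methoxymethoxy)phenyl]but-2-en-1-yl phosphate
Conditions: ClP(O)(OEt)2 (1.2 equiv), Et3N (1.5 equiv), DMAP (10 mol %), CH2Cl2, 0 °C
Reagents that add atoms: diethyl chlorophosphate, CCOP(=O)(Cl)OCC
Why: O-phosphorylation of the primary allylic alcohol installs the leaving group needed for Cu-catalysed SN2′ substitution.

**Step 5**
Reactants: 7 3-hydroxy-4,5-dimethoxybenzaldehyde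
Product: 8 3,4-dimethoxy-5-(methoxymethoxy)benzaldehyde
Conditions: MOMCl (1.3 equiv), i-Pr2NEt (1.5 equiv), CH2Cl2, 0 °C → rt
Reagents that add atoms: chloromethyl methyl ether (MOMCl), COCCl
Why: MOM protection of the phenol by O-alkylation, as in step 1.

**Step 6**
Reactants: 8 3,4-dimethoxy-5-(methoxymethoxy)benzaldehyde
Product: 9 5-ethynyl-1,2-dimethoxy-3-(methoxymethoxy)benzene
Conditions: dimethyl (1-diazo-2-oxopropyl)phosphonate (1.3 equiv), K2CO3 (2 equiv), MeOH, 0 °C → rt
Reagents that add atoms: dimethyl (1-diazo-2-oxopropyl)phosphonate (Ohira–Bestmann reagent), CC(=O)C(=[N+]=[N-])P(=O)(OC)OC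
Why: Seyferth–Gilbert homologation (Ohira–Bestmann variant): HWE-type olefination to a diazoalkene, loss of N2 and a 1,2-H shift give the terminal aryl alkyne.

**Step 7**
Reactants: 9 5-ethynyl-1,2-dimethoxy-3-(methoxymethoxy)benzene (1.6 equiv); 6 diethyl (2E)-4-[3-methoxy-4-(methoxymethoxy)phenyl]but-2-en-1-yl phosphate
Product: 11 (3S)-5-[3,4-dimethoxy-5-(methoxymethoxy)phenyl]-3-{[3-methoxy-4-(methoxymethoxy)phenyl]methyl}pent-1-en-4-yne, via alkynylalane 10 (not isolated)
Conditions: 9, DIBAL-H (1.5 equiv), Et3N (5 mol %), hexanes, 22 °C, 3 h; then 6, chiral sulfonate-bearing NHC–Ag complex (2.5 mol %), CuCl2·2H2O (5 mol %), THF, −30 °C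
Reagents that add atoms: none
Why: Cu-catalysed enantioselective allylic substitution (SN2′ allylic alkynylation): the NHC–Cu–alkynyl species attacks the γ-carbon of the E-allyl phosphate anti to the leaving group, and the chiral NHC selects the alkene face, so the only stereocentre is created (S) in the fragment-joining step.

**Step 8**
Reactants: 11 (3S)-5-[3,4-dimethoxy-5-(methoxymethoxy)phenyl]-3-{[3-methoxy-4-(methoxymethoxy)phenyl]methyl}pent-1-en-4-yne
Product: 13 (2R)-4-[3,4-dimethoxy-5-(methoxymethoxy)phenyl]-2-{[3-methoxy-4-(methoxymethoxy)phenyl]methyl}but-3-yn-1-ol, via aldehyde 12 (not isolated)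
Conditions: O3, CH2Cl2/MeOH 4:1, Sudan III indicator, −78 °C; then NaBH4 (5 equiv), −78 → 0 °C
Reagents that add atoms: ozone, O=[O+][O-]
Why: Ozonolysis with reductive (NaBH4) work-up excises the terminal CH2; the terminal alkene reacts far faster than the aryl alkyne, and the epimerisable α-alkynyl aldehyde is reduced as it forms, so the centre is untouched (S to R is only a CIP priority change).

**Step 9**
Reactants: 13 (2R)-4-[3,4-dimethoxy-5-(methoxymethoxy)phenyl]-2-{[3-methoxy-4-(methoxymethoxy)phenyl]methyl}but-3-yn-1-ol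
Product: 14 (3E,4R)-3-{[3,4-dimethoxy-5-(methoxymethoxy)phenyl]methylidene}-4-{[3-methoxy-4-(methoxymethoxy)phenyl]methyl}oxolan-2-one
Conditions: PdCl2 (5 mol %), PPh3 (10 mol %), SnCl2 (10 mol %), CO (8 atm), MeCN, 75 °C
Reagents that add atoms: carbon monoxide, [C-]#[O+]
Why: Pd-catalysed cyclocarbonylation of a homopropargylic alcohol (Norton-type intramolecular alkoxycarbonylation): the Pd–CO2R unit adds syn and exo across the alkyne and the vinyl–Pd is protonated with retention, so H ends cis to C=O (E-benzylidene) and the ring closes as a pure addition; C4 is not involved.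

**Step 10**
Reactants: 14 (3E,4R)-3-{[3,4-dimethoxy-5-(methoxymethoxy)phenyl]methylidene}-4-{[3-methoxy-4-(methoxymethoxy)phenyl]methyl}oxolan-2-one
Product: 15 (3E,4R)-3-[(3-hydroxy-4,5-dimethoxyphenyl)methylidene]-4-[(4-hydroxy-3-methoxyphenyl)methyl]oxolan-2-one (CNP0187799.1)
Conditions: 2 M HCl, MeOH/THF 2:1, 45 °C
Reagents that add atoms: none
Why: Acid-catalysed acetal cleavage (MOM removal) in methanol, which traps the CH2 unit as dimethoxymethane; the E-alkylidene lactone and C4 are stable to dilute acid.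

**Compound list**
1 | eugenol (4-allyl-2-methoxyphenol) | COc1cc(CC=C)ccc1O | starting material
2 | 4-allyl-2-methoxy-1-(methoxymethoxy)benzene | COCOc1ccc(CC=C)cc1OC | intermediate
3 | methyl acrylate | C=CC(=O)OC | starting material
4 | methyl (2E)-4-[3-methoxy-4-(methoxymethoxy)phenyl]but-2-enoate | COCOc1ccc(C/C=C/C(=O)OC)cc1OC | intermediate
5 | (2E)-4-[3-methoxy-4-(methoxymethoxy)phenyl]but-2-en-1-ol | COCOc1ccc(C/C=C/CO)cc1OC | intermediate
6 | diethyl (2E)-4-[3-methoxy-4-(methoxymethoxy)phenyl]but-2-en-1-yl phosphate | COCOc1ccc(C/C=C/COP(=O)(OCC)OCC)cc1OC | intermediate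
7 | 3-hydroxy-4,5-dimethoxybenzaldehyde | O=Cc1cc(O)c(OC)c(OC)c1 | starting material
8 | 3,4-dimethoxy-5-(methoxymethoxy)benzaldehyde | O=Cc1cc(OCOC)c(OC)c(OC)c1 | intermediate
9 | 5-ethynyl-1,2-dimethoxy-3-(methoxymethoxy)benzene | C#Cc1cc(OCOC)c(OC)c(OC)c1 | intermediate
10 | {[3,4-dimethoxy-5-(methoxymethoxy)phenyl]ethynyl}bis(2-methylpropyl)alumane (not isolated) | CC(C)C[Al](CC(C)C)C#Cc1cc(OCOC)c(OC)c(OC)c1 | intermediate
11 | (3S)-5-[3,4-dimethoxy-5-(methoxymethoxy)phenyl]-3-{[3-methoxy-4-(methoxymethoxy)phenyl]methyl}pent-1-en-4-yne | COCOc1ccc(C[C@H](C#Cc2cc(OCOC)c(OC)c(OC)c2)C=C)cc1OC | intermediate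
12 | (2R)-4-[3,4-dimethoxy-5-(methoxymethoxy)phenyl]-2-{[3-methoxy-4-(methoxymethoxy)phenyl]methyl}but-3-ynal (not isolated) | COCOc1ccc(C[C@H](C#Cc2cc(OCOC)c(OC)c(OC)c2)C=O)cc1OC | intermediate
13 | (2R)-4-[3,4-dimethoxy-5-(methoxymethoxy)phenyl]-2-{[3-methoxy-4-(methoxymethoxy)phenyl]methyl}but-3-yn-1-ol | COCOc1ccc(C[C@H](C#Cc2cc(OCOC)c(OC)c(OC)c2)CO)cc1OC | intermediate
14 | (3E,4R)-3-{[3,4-dimethoxy-5-(methoxymethoxy)phenyl]methylidene}-4-{[3-methoxy-4-(methoxymethoxy)phenyl]methyl}oxolan-2-one | COCOc1ccc(C[C@H]2COC(=O)/C2=C/c2cc(OCOC)c(OC)c(OC)c2)cc1OC | intermediate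
15 | (3E,4R)-3-[(3-hydroxy-4,5-dimethoxyphenyl)methylidene]-4-[(4-hydroxy-3-methoxyphenyl)methyl]oxolan-2-one | COc1cc(C[C@H]2COC(=O)/C2=C/c2cc(O)c(OC)c(OC)c2)ccc1O | target

**Totals**
Total step count: 10. Longest linear sequence: 8 (steps 1–4, then 7–10).

**Steps most likely to fail, with fallbacks**

Step 7 (Cu-catalysed allylic alkynylation): the ee and SN2′ selectivity are untested for this Lewis-basic, alkyl-substituted phosphate, and the ligand is specialised. The fallback sets out from allylic alcohol 5 and returns at alcohol 13. Sharpless asymmetric epoxidation of 5 (Ti(OiPr)4, D-(−)-diethyl tartrate, t-BuOOH, 4 Å MS, CH2Cl2, −20 °C) gives [(2R,3R)-3-{[3-methoxy-4-(methoxymethoxy)phenyl]methyl}oxiran-2-yl]methanol F1. Alkynylalane 10 (3 equiv, toluene, 0 °C → rt) opens it at C3 with inversion to the (2S,3R)-alkynyl-1,2-diol F2. NaIO4 (THF/pH 7 buffer, 0 °C) cleaves the glycol to aldehyde 12, which is reduced at once with NaBH4 to 13. The stereocentre then comes from reagent-controlled epoxidation plus SN2 inversion instead of asymmetric Cu catalysis.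

Step 8 (ozonolysis/reduction): ozone may attack the electron-rich arenes or the alkyne, and aldehyde 12 can epimerise or isomerise to the allenal. The fallback sets out from 2 and 9 (as alane 10) and returns at 13, bringing in the CH2OH carbon as formaldehyde so that no alkene cleavage and no α-alkynyl aldehyde is needed. Ozonolysis of 2 (O3, CH2Cl2, −78 °C; PPh3) gives 2-[3-methoxy-4-(methoxymethoxy)phenyl]acetaldehyde F3. 1,2-Addition of alane 10 (toluene, −20 °C) gives the racemic propargylic alcohol F4, and Dess–Martin oxidation gives the ynone F5. Noyori transfer hydrogenation (RuCl[(S,S)-TsDPEN](p-cymene), i-PrOH, rt) gives the (S)-propargylic alcohol F6, and MsCl/Et3N (CH2Cl2, −78 °C) gives the (S)-mesylate F7. Pd(OAc)2/PPh3 (5 mol %), Et2Zn (3 equiv) and monomeric formaldehyde in THF at −20 °C (Marshall allenylzinc chemistry: anti-SN2′ palladation, Pd-to-Zn exchange, syn-SE2′ addition, net inversion) then give 13.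

Step 9 (cyclocarbonylation): internal aryl alkynes react more slowly than terminal ones, and the HCl/SnCl2 medium may strip MOM groups (harmless, since step 10 removes them) or hydrochlorinate the alkyne. The fallback sets out from 13 and returns at 14, using reductive carboxylation with CO2 instead of alkoxycarbonylation with CO. Ni(cod)2 (5 mol %), CsF, Et2Zn (3 equiv), CO2 (1 atm), MeCN, 60 °C effect syn-hydrocarboxylation: the oxanickelacycle forms its C–CO2 bond at the alkyl-bearing alkyne carbon, and the Ni–C(aryl) bond becomes C–H. This gives the (E)-hydroxy acid F8 with the same geometry, which is lactonised with EDC·HCl/DMAP (CH2Cl2, rt) to 14.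

**Further compounds**
F1 | step 7 | [(2R,3R)-3-{[3-methoxy-4-(methoxymethoxy)phenyl]methyl}oxiran-2-yl]methanol | OC[C@H]1O[C@@H]1Cc1ccc(OCOC)c(OC)c1
F2 | step 7 | (2S,3R)-5-[3,4-dimethoxy-5-(methoxymethoxy)phenyl]-3-{[3-methoxy-4-(methoxymethoxy)phenyl]methyl}pent-4-yne-1,2-diol | OC[C@@H](O)[C@H](Cc1ccc(OCOC)c(OC)c1)C#Cc1cc(OCOC)c(OC)c(OC)c1
F3 | step 8 | 2-[3-methoxy-4-(methoxymethoxy)phenyl]acetaldehyde | O=CCc1ccc(OCOC)c(OC)c1
F4 | step 8 | rac-4-[3,4-dimethoxy-5-(methoxymethoxy)phenyl]-1-[3-methoxy-4-(methoxymethoxy)phenyl]but-3-yn-2-ol | OC(Cc1ccc(OCOC)c(OC)c1)C#Cc1cc(OCOC)c(OC)c(OC)c1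
F5 | step 8 | 4-[3,4-dimethoxy-5-(methoxymethoxy)phenyl]-1-[3-methoxy-4-(methoxymethoxy)phenyl]but-3-yn-2-one | O=C(Cc1ccc(OCOC)c(OC)c1)C#Cc1cc(OCOC)c(OC)c(OC)c1
F6 | step 8 | (2S)-4-[3,4-dimethoxy-5-(methoxymethoxy)phenyl]-1-[3-methoxy-4-(methoxymethoxy)phenyl]but-3-yn-2-ol | COCOc1ccc(C[C@H](O)C#Cc2cc(OCOC)c(OC)c(OC)c2)cc1OC
F7 | step 8 | (2S)-4-[3,4-dimethoxy-5-(methoxymethoxy)phenyl]-1-[3-methoxy-4-(methoxymethoxy)phenyl]but-3-yn-2-yl methanesulfonate | COCOc1ccc(C[C@H](OS(C)(=O)=O)C#Cc2cc(OCOC)c(OC)c(OC)c2)cc1OC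
F8 | step 9 | (2E)-3-[3,4-dimethoxy-5-(methoxymethoxy)phenyl]-2-{(2R)-1-hydroxy-3-[3-methoxy-4-(methoxymethoxy)phenyl]propan-2-yl}prop-2-enoic acid | OC[C@H](Cc1ccc(OCOC)c(OC)c1)/C(C(=O)O)=C\c1cc(OCOC)c(OC)c(OC)c1
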